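# Proposed total synthesis of CNP0320538.1 by a formyl-endo Diels–Alder reaction with a C9 relay stereocentre

## The problem

CNP0320538.1 (29) is an 8,12-elemanolide: a single cyclohexane (C5–C10, elemane numbering) with six contiguous stereocentres, across whose C7–C8 bond an α-methylene-γ-butyrolactone (C11, C12, C13) is trans-fused, so the whole task is substituent control around one ring. Taking β as the ring face that bears the C10 methyl group, C10 also carries the vinyl group (C1=C2, α), C5 the acrolein arm (C4 with the C3 methylene and the C15 formyl group, β), C6 a free hydroxyl (β), C7 the lactone carbon C11 (β), C8 the lactone oxygen (α) and C9 the angelate (α). The quaternary C10 and its neighbour C5, whose carbon arms are trans, cannot be adjusted afterwards and have to be set together, ideally with the flanking oxygens at C6 and C9. Of these, a C9 oxygen placed on the β face can pass its configuration to C7 by a suprafacial sigmatropic shift, and the C8=C9 alkene left behind can take both remaining oxygens by syn-dihydroxylation of the α face. Four functions tolerate little: the α-methylene lactone and the 2-substituted acrolein are Michael acceptors that do not survive ylides, amide bases or hydrides; the angelate isomerises to the tiglate under base or long heating and must be put on a hindered axial hydroxyl; and the C6 hydroxyl, cis to the lactone carbon, can translactonise under base. Since an osmylation is part of the plan, the vinyl group and both exocyclic methylenes can only appear after it, which fixes the order of the late steps. The feature that opens the structure is the C5–C10 bond with trans carbon arms, flanked by the oxygenated C6 and C9 with C7 and C8 between them: the retron of a [4+2] adduct of a trisubstituted fumarate-type alkene (C5=C10) and a (1E,3E)-1,4-dioxygenated butadiene (C6–C7=C8–C9).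

## Retrosynthesis

**Unmasking (29 ⇒ 28 ⇒ 26).** The last bonds made are the C11=C13 double bond, by loss of trimethylamine from the quaternised Mannich base of 26, and the free C6 hydroxyl, by O–Si cleavage of 28. Making the methylene lactone at the end with an amide base would destroy the enal and the angelate, and carrying it free would forbid ylides. Keeping it as the dimethylamine adduct from 16 onward avoids both problems. The precursor 26 has one Michael acceptor less than 29. The forward reagents (MeI, NaHCO3, HF·pyridine) must leave the enal, the esters and C5 alone.

**Acrolein arm (26 ⇒ 24 ⇒ 22).** C4=C3 is cut by a retro-Mannich methylenation to aldehyde 24, and C4–C15 by a retro-homologation to aldehyde 22, whose formyl carbon is C4. Building the arm from a C5 ester through a ketone would need organometallic additions that the lactone does not survive. 22 is two carbons and one acceptor simpler. The forward steps must not epimerise C5 or expel the C6 silyloxy group.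

**Vinyl group (22 ⇒ 21 ⇒ 20 ⇒ 19 ⇒ 18).** The C1=C2 bond is cut by a retro-Wittig methylenation to the neopentylic aldehyde 20, which is traced to alcohol 19 and silyl ether 18. The C5 formyl group stays masked as its dimethyl acetal as far as 21, so the two arms never compete. Working on the C10 arm first lets fluoride remove the primary silyl ether while the acetal is inert, and lets the acetal be hydrolysed when only one hindered silyl ether is left. The forward Wittig reaction must succeed on an aldehyde attached to a quaternary carbon.

**Angelate and C13 (18 ⇒ 16 + 17; 16 ⇒ 15).** The ester C–O bond at C9 is cut to alcohol 16 and angelic acid (17). Esterifying here rather than last makes the angelate the protecting group of C9 during the aldehyde chemistry at C10, where a free alkoxide could open the ring by retro-aldol cleavage. The C11–C13 bond is then cut by a retro-Mannich step to lactone 15. This has to precede the angelate because it needs an amide base. 15 is simpler by the acyl group and the amine.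

**Lactone and the C8/C9 oxygens (15 ⇒ 13).** The lactone C–O bond and both C–O bonds at C8 and C9 are removed together: 15 comes from the alkenyl acid 13 by syn-dihydroxylation and lactonisation. Halo- or epoxide-lactonisation would put the lactone oxygen cis to C11. Only the dihydroxylation places both oxygens trans to the C7 arm and cis to each other. 13 has two stereocentres and one ring fewer. The forward step must attack the α face and needs a substrate with a single alkene.

**C7–C11 (13 ⇒ 10).** This bond is cut by a retro-Ireland–Claisen rearrangement to the allylic acetate 10, which returns the alkene to C7=C8 and an oxygen to the β face of C9. An intermolecular alkylation or conjugate addition at C7 would have to find the β face next to the C6 oxygen unaided. The sigmatropic shift transfers the C9 configuration instead. 10 lacks the C7 stereocentre and the C2 side chain.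

**Differentiation of the cycloadduct (10 ⇒ 9 ⇒ 8 ⇒ 7 ⇒ 6).** Only functional groups change between 10 and the cycloadduct 6: acetate 10 from alcohol 9, silyl ethers of 9 from triol 8, 8 by hydride reduction of acetal 7, 7 by acetalisation of 6. The two arms are told apart by the oxidation levels they are born with (formyl to acetal, ester to hydroxymethyl). The two ring oxygens are told apart by the steric difference between the C6 hydroxyl and the neopentylic C9 hydroxyl. The forward sequence must avoid base while the β-acetoxy aldehyde is present.

**Ring (6 ⇒ 4 + 5).** The C9–C10 and C5–C6 bonds are cut in a retro-[4+2] to enal ester 4 and diene 5. Unlike the cuts that close the ring from an open chain (below), this one sets C5, C6, C9 and C10 at once from alkene geometries and starts from C4/C5 building blocks. The placement of the two carbonyl groups in the dienophile decides the outcome. A Lewis-acid-bound formyl group takes the endo position with open-chain dienes, and the exo preference of α-methyl enals is tied to cyclopentadiene. The formyl group is therefore put on C5, which must be cis to the C6 oxygen, and the ester on C10, which must be trans to the C9 oxygen. The isomer with the formyl group on the methyl-bearing carbon would have to react through the disfavoured exo mode. The forward reaction needs endo-formyl selectivity, one enantioface and enough reactivity from a bis(acyloxy)diene.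

**Dienophile (4 ⇒ 1 + 2).** The C=C bond of 4 is cut by a retro-Wittig reaction to the stabilised ylide 1 and glyoxal mono(dimethyl acetal) 2, both purchased. The required E geometry is the normal outcome, and acetal 3 is hydrolysed in the same operation.

## Roads not taken

**Alternative 1: radical cascade folding a chain into both rings.**
- Cut: C7–C11 and C5–C6, so that neither ring exists before the key step.
- Forward key step: hexabutylditin under irradiation abstracts bromine from a bromoacetal tethered to the C8 oxygen. The C11 radical closes 5-exo onto C7 of a ketene dithioacetal, the dithiane-stabilised C6 radical closes 6-exo onto C5 of a 2-(stannylmethyl)acrylate, and loss of the tin radical forms C4=C3, giving A1.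
- Merits: two rings and two C–C bonds in one operation. The vinyl group and the C4=C3 methylene are in place from the start, and no oxygen relay is needed for C11.
- Weak points:
  - The chain must already carry C8, C9 and the quaternary C10, set by acyclic control.
  - The second closure joins a hindered tertiary radical to the carbon next to the quaternary centre, where reduction or hydrogen-atom transfer can intervene.
  - The C7/C8 fusion and C5 arise under substrate control, with nothing that guarantees the trans relationship.
  - A1 still needs dithiane removal, a β-selective reduction at C6, acetal oxidation, methylenation at C11 and conversion of the acrylate ester into the enal.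
- Comparison: in bond economy the cascade is the better plan, and it has the two alkenes that the chosen route only reaches in steps 13 and 16. The chosen plan sets against this a concerted step whose four stereocentres follow from fixed alkene geometries, stereospecific follow-up reactions for C7, C8 and C9, and purchased starting materials.

**Alternative 2: allylboration ring closure at the quaternary carbon.**
- Cut: the C9–C10 bond, with the trans-lactone already present.
- Forward key step: an aldehyde group at C9 is attacked intramolecularly by the γ-carbon (C10) of a tethered (Z)-allyl pinacolboronate through a cyclic transition state. This closes the cyclohexane and creates the quaternary centre, the vinyl group and the C9 hydroxyl of A2.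
- Merits: C10 follows stereospecifically from the boronate geometry. The C9 hydroxyl is free for direct angeloylation. The methylene lactone needs no separate step, and the endgame from A2 is short (acylation, ether cleavage, oxidation, desilylation). This is clearly better than the ten steps the chosen route needs after its lactone is formed.
- Weak points:
  - C5, C6, C7 and C8 plus a trisubstituted Z-allylboronate must be assembled on an open chain, a long linear preparation.
  - The aldehyde sits next to the acyloxy-bearing C8 and can epimerise or eliminate.
  - The methylene lactone is exposed throughout the assembly.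
  - The C9 configuration (an axial alcohol beside the quaternary carbon) depends on which bicyclic transition state is preferred.
- Comparison: this route is shorter after ring closure and longer and less certain before it. The chosen plan pays for its long endgame with a ring that is built, with four stereocentres, in its second step.

**Alternative 3: indium Barbier ring closure at C6–C7.**
- Cut: the C6–C7 bond.
- Forward key step: indium metal converts a (Z)-2-(bromomethyl)enoate into an allylindium species whose γ-carbon (C7) adds to a tethered aldehyde group at C6. This closes the ring and moves the double bond to C11=C13, giving A3.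
- Merits: mild, water-tolerant conditions that leave the angelate untouched. The methylene of the future lactone is produced by the ring closure itself. The vinyl group and the C4=C3 methylene are present, and only desilylation with lactonisation, ether cleavage and oxidation remain. In functional-group economy it is the best of the four plans.
- Weak points:
  - In the required isomer the new C6 hydroxyl is cis to the acrylate arm and would close onto C12 to give the cis-fused 6,12-lactone before the C8 oxygen is freed, which is the wrong lactone.
  - The aldehyde group is attached to the epimerisable C5.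
  - The C6/C7 relationship depends on the conformation of a heavily substituted chain.
  - C5, C8, C9 and the quaternary C10 must again be set without a ring.
- Comparison: the chosen plan needs a Mannich detour and a late Wittig reaction that this route avoids. In return it keeps the C6 oxygen silylated from step 5 to the last step and derives every ring stereocentre from a cyclic, stereospecific event.

Key step: step 2

## Remarks before the steps

- TBS = tert-butyldimethylsilyl. The α/β descriptors and the elemane numbering defined in the first section are used in all compound names.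
- Assumption on the catalyst sense: the protonated (S)-oxazaborolidine is taken to shield the same face of the bound s-trans enal as it does for simple 2-substituted acroleins, which leads to 6. If the opposite sense is found, the (R)-catalyst, equally accessible, is used.
- The oxazaborolidine is prepared beforehand from (S)-α,α-diphenylprolinol and o-tolylboronic acid with azeotropic removal of water and is activated in the flask with HN(SO2CF3)2. As a catalyst it is not counted as a step.
- Dienophile 4 is made in step 1 and is not presumed to be on the shelf.

## Route

Step 1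
Reactants: 1 ethyl 2-(triphenyl-λ5-phosphanylidene)propanoate; 2 2,2-dimethoxyacetaldehyde
Product: 4 ethyl (E)-2-methyl-4-oxobut-2-enoate, via acetal ester 3 (not isolated)
Conditions: CH2Cl2, rt; then 1 M HCl, acetone, rt
Reagents that add atoms: water, O
Why: Wittig olefination with a stabilised α-branched ylide gives the E-trisubstituted enoate (ester trans to the acetal carbon), and the allylic dimethyl acetal 3 is hydrolysed by dilute acid in the same flask; no stereocentre is formed.

Step 2
Reactants: 4 ethyl (E)-2-methyl-4-oxobut-2-enoate; 5 (1E,3E)-buta-1,3-diene-1,4-diyl diacetate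
Product: 6 ethyl (1S,2S,5R,6S)-2,5-diacetoxy-6-formyl-1-methylcyclohex-3-ene-1-carboxylate (cycloadduct; C10 α-CO2Et/β-CH3; C9 β-OAc; C6 β-OAc; C5 β-CHO)
Conditions: (S)-tetrahydro-3,3-diphenyl-1-(2-methylphenyl)-1H,3H-pyrrolo[1,2-c][1,3,2]oxazaborole (20 mol%), HN(SO2CF3)2 (18 mol%), 5 (2 equiv), CH2Cl2, −78 → −20 °C
Reagents that add atoms: none
Why: The protonated oxazaborolidine binds the formyl oxygen of 4 in the s-trans enal and lowers the LUMO of the C5=C10 alkene, and 5 adds in one concerted, asynchronous, suprafacial [4+2] event in which bonding to C10, the β-carbon of the activated enal, runs ahead. The closest known reaction type is the oxazaborolidinium-catalysed Diels–Alder reaction of enals and β-formyl acrylates with 1-oxygenated or 1-acyloxy dienes. The cyclohexene ring (C5–C10) is closed by intermolecular [4+2] cycloaddition, which forms the C9–C10 and C5–C6 bonds. The E geometry of 4 fixes the C5 formyl group trans to the C10 ester and cis to the C10 methyl group, and the E,E geometry of 5 fixes the C6 and C9 acetoxy groups cis to each other. The endo position of the boron-bound formyl group places it, and with it the C10 methyl group, on the face of the two acetoxy groups, which gives the C5/C6 and C9/C10 relationships of 6. The absolute configuration comes from the catalyst, whose aryl groups shield one face of the bound enal. The step needs endo-formyl selectivity and one enantioface; the first is the normal preference of a Lewis-acid-bound formyl group with open-chain dienes, which is why the formyl group sits on C5 and not on C10, and the second is the task of the catalyst. The diene is symmetric, so no regiochemical question arises.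

Step 3
Reactants: 6 cycloadduct
Product: 7 ethyl (1S,2S,5R,6S)-2,5-diacetoxy-6-(dimethoxymethyl)-1-methylcyclohex-3-ene-1-carboxylate (C5 dimethyl acetal of 6)
Conditions: HC(OMe)3, PPTS (cat.), MeOH, rt
Reagents that add atoms: trimethyl orthoformate, COC(OC)OC
Why: Acid-catalysed acetalisation with the orthoformate as water scavenger; it removes the β-acetoxy aldehyde, which is prone to lose acetic acid, and marks the C5 arm as the future C4 at the aldehyde oxidation level.

Step 4
Reactants: 7 C5 dimethyl acetal of 6
Product: 8 cyclohex-7-ene triol (C10 α-CH2OH/β-CH3; C9 β-OH; C6 β-OH; C5 β-CH(OMe)2)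
Conditions: LiAlH4, THF, 0 °C → rt; aq. NaOH work-up
Reagents that add atoms: none
Why: Hydride reduction turns the neopentylic ester into the C10 hydroxymethyl group and cleaves both acetates while the acetal is inert; afterwards no β-acyloxy carbonyl unit is left that could eliminate.

Step 5
Reactants: 8 cyclohex-7-ene triol
Product: 9 bis-silyl ether (C10 α-CH2OTBS; C6 β-OTBS; free C9 β-OH; C5 β-CH(OMe)2; C7=C8)
Conditions: TBSCl (2.1 equiv), imidazole, DMF, 0 °C
Reagents that add atoms: tert-butyldimethylsilyl chloride, CC(C)(C)[Si](C)(C)Cl
Why: Silyl ether formation under imidazole catalysis is very sensitive to steric hindrance: the primary hydroxyl and the C6 hydroxyl react, whereas the C9 hydroxyl, next to the quaternary C10 and cis to its methyl group, is expected to stay free.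

Step 6
Reactants: 9 bis-silyl ether
Product: 10 C9 β-acetate of 9
Conditions: Ac2O, DMAP (cat.), pyridine, CH2Cl2, rt
Reagents that add atoms: acetic anhydride, CC(=O)OC(C)=O
Why: DMAP-catalysed acetylation through the N-acetylpyridinium ion reaches the hindered secondary hydroxyl and installs the only enolisable ester in the molecule.

Step 7
Reactants: 10 C9 β-acetate of 9
Product: 13 C7 β-acetic acid (C7 β-CH2CO2H; C8=C9; C10 α-CH2OTBS; C6 β-OTBS; C5 β-CH(OMe)2), via silyl ketene acetal 11 (not isolated), via trimethylsilyl ester 12 (not isolated)
Conditions: LiN(iPr)2, Me3SiCl, Et3N, THF, −78 → 65 °C; then H2O/MeOH, rt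
Reagents that add atoms: none
Why: Ireland–Claisen rearrangement: the O-silyl ketene acetal 11 undergoes a suprafacial [3,3] shift, so C11 is delivered to C7 on the β face from which the C9 oxygen departs and the alkene moves to C8=C9; silyl ester 12 is hydrolysed on work-up. The β-oxygen at C9, wrong for the target, is thereby spent as the relay that sets C7.

Step 8
Reactants: 13 C7 β-acetic acid
Product: 15 trans-fused 8,12-olide with free 9α-OH (C10 α-CH2OTBS; C6 β-OTBS; C5 β-CH(OMe)2), via dihydroxy acid 14 (not isolated)
Conditions: OsO4 (5 mol%), NMO, acetone/H2O, rt; then EDC·HCl, DMAP (cat.), CH2Cl2, rt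
Reagents that add atoms: osmium tetroxide, O=[Os](=O)(=O)=O; N-methylmorpholine N-oxide, C[N+]1([O-])CCOCC1; water, O
Why: Catalytic OsO4/NMO syn-dihydroxylation should occur on the α face, opposite the pseudoaxial C10 methyl group, the axial C6 silyloxy group and the C7 side chain, and sets C8 and C9. Carbodiimide lactonisation of 14 then closes the five-membered lactone onto the equatorial C8 hydroxyl (trans fusion), since the C9 hydroxyl could only give a bridged ring and the C6 oxygen is silylated.

Step 9
Reactants: 15 trans-fused 8,12-olide with free 9α-OH
Product: 16 13-(dimethylamino)-11βH-8,12-olide with free 9α-OH (Mannich base of 15)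
Conditions: LiN(iPr)2 (2.5 equiv), THF, −78 °C; CH2=NMe2+ I−, −78 → 0 °C
Reagents that add atoms: N,N-dimethylmethyleneiminium iodide, C=[N+](C)C.[I-]
Why: Mannich reaction of the lithium lactone enolate (the C9 alkoxide is a spectator) with the preformed iminium salt; the electrophile enters C11 from the α face, anti to the C7–C6 bond. The amine is kept as a mask of the α-methylene lactone that tolerates the ylide and oxidation steps to come; either C11 epimer would serve.

Step 10
Reactants: 16 Mannich base of 15; 17 angelic acid ((Z)-2-methylbut-2-enoic acid)
Product: 18 9α-angelate of 16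
Conditions: 17, 2,4,6-Cl3C6H2COCl, Et3N, toluene, rt; then 16, DMAP, toluene, 50 °C
Reagents that add atoms: none
Why: Yamaguchi esterification: the mixed 2,4,6-trichlorobenzoic anhydride of 17 acylates the hindered axial C9 hydroxyl through the acylpyridinium ion, a protocol known to keep the Z geometry of angelates; from here on the angelate also protects C9.

Step 11
Reactants: 18 9α-angelate of 16
Product: 19 C10 α-hydroxymethyl compound (primary silyl ether of 18 removed)
Conditions: HF·pyridine, pyridine, THF, 0 °C
Reagents that add atoms: none
Why: Buffered HF·pyridine cleaves the primary silyl ether much faster than the hindered secondary one at C6 and, being non-aqueous, leaves the dimethyl acetal alone.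

Step 12
Reactants: 19 C10 α-hydroxymethyl compound
Product: 20 C10 α-formyl compound
Conditions: (COCl)2, DMSO, CH2Cl2, −78 °C; Et3N, −78 → 0 °C
Reagents that add atoms: none
Why: Swern oxidation gives the non-enolisable neopentylic aldehyde and tolerates the tertiary amine; because C9 is acylated, no retro-aldol opening of the C9–C10 bond can start.

Step 13
Reactants: 20 C10 α-formyl compound
Product: 21 C10 α-vinyl compound (C5 β-CH(OMe)2 retained)
Conditions: Ph3PCH3Br, KN(SiMe3)2, THF, 0 °C; then 20, −78 → 0 °C
Reagents that add atoms: methyltriphenylphosphonium bromide, C[P+](c1ccccc1)(c1ccccc1)c1ccccc1.[Br-]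
Why: Wittig methylenation with the small, reactive unstabilised ylide converts the hindered aldehyde into the C1=C2 vinyl group at low temperature, where the esters, the lactone and the acetal do not react.

Step 14
Reactants: 21 C10 α-vinyl compound
Product: 22 C5 β-formyl compound
Conditions: PPTS (2 equiv), acetone/H2O (10:1), 45 °C
Reagents that add atoms: water, O
Why: Mild acid hydrolysis of the dimethyl acetal; the amine is protonated and only the hindered secondary silyl ether has to survive, so no selectivity problem between silyl groups remains.

Step 15
Reactants: 22 C5 β-formyl compound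
Product: 24 C5 β-(2-oxoethyl) aldehyde (C4H2–C15HO), via enol ether 23 (not isolated)
Conditions: MeOCH2PPh3Cl, KN(SiMe3)2, THF, −78 → 0 °C; then 1 M HCl, THF, 0 °C
Reagents that add atoms: (methoxymethyl)triphenylphosphonium chloride, COC[P+](c1ccccc1)(c1ccccc1)c1ccccc1.[Cl-]; water, O
Why: Wittig one-carbon homologation with the methoxymethylene ylide gives enol ether 23 (E/Z mixture), whose acid hydrolysis delivers C15 as the formyl group. A slight excess of phosphonium salt keeps free base away from the β-silyloxy aldehyde, and the equatorial C5 centre is the more stable epimer and should be retained.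

Step 16
Reactants: 24 C5 β-(2-oxoethyl) aldehyde
Product: 26 6-O-TBS 13-(dimethylamino)-11,13-dihydro derivative of 29 (acrolein arm complete), via β-amino aldehyde 25 (not isolated)
Conditions: CH2=NMe2+ I−, Et3N, CH2Cl2, rt
Reagents that add atoms: N,N-dimethylmethyleneiminium iodide, C=[N+](C)C.[I-]
Why: Mannich α-methylenation: the enol of 24 adds to the iminium salt and the β-amino aldehyde 25 loses dimethylamine under the amine base to give the 2-substituted acrolein. 24 is the only carbonyl compound with an α-methylene group, so the lactone and the esters are not touched.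

Step 17
Reactants: 26 6-O-TBS 13-(dimethylamino)-11,13-dihydro derivative of 29
Product: 28 6-O-tert-butyldimethylsilyl ether of 29, via trimethylammonium iodide 27 (not isolated)
Conditions: MeI, THF, rt; then aq. NaHCO3, EtOAc, rt
Reagents that add atoms: none
Why: N-Methylation of the Mannich base followed by Hofmann-type β-elimination under bicarbonate unmasks the α-methylene lactone; MeI does not react with the enal, the esters or the silyl ether.

Step 18
Reactants: 28 6-O-tert-butyldimethylsilyl ether of 29
Product: 29 CNP0320538.1
Conditions: HF·pyridine, THF, 0 °C → rt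
Reagents that add atoms: none
Why: Fluoride-mediated cleavage of the last silyl ether under weakly acidic, non-basic conditions, chosen so that neither translactonisation to the C6 oxygen nor conjugate addition to the two acceptors can occur.

## Compound list

1 | ethyl 2-(triphenyl-λ5-phosphanylidene)propanoate | CCOC(=O)C(C)=P(c1ccccc1)(c1ccccc1)c1ccccc1 | starting material
2 | 2,2-dimethoxyacetaldehyde | COC(OC)C=O | starting material
3 | ethyl (E)-4,4-dimethoxy-2-methylbut-2-enoate | CCOC(=O)/C(C)=C/C(OC)OC | intermediate
4 | ethyl (E)-2-methyl-4-oxobut-2-enoate | CCOC(=O)/C(C)=C/C=O | intermediate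
5 | (1E,3E)-buta-1,3-diene-1,4-diyl diacetate | CC(=O)O/C=C/C=C/OC(C)=O | starting material
6 | ethyl (1S,2S,5R,6S)-2,5-diacetoxy-6-formyl-1-methylcyclohex-3-ene-1-carboxylate (cycloadduct; C10 α-CO2Et/β-CH3; C9 β-OAc; C6 β-OAc; C5 β-CHO) | CCOC(=O)[C@]1(C)[C@@H](OC(C)=O)C=C[C@@H](OC(C)=O)[C@H]1C=O | intermediate
7 | ethyl (1S,2S,5R,6S)-2,5-diacetoxy-6-(dimethoxymethyl)-1-methylcyclohex-3-ene-1-carboxylate (C5 dimethyl acetal of 6) | CCOC(=O)[C@]1(C)[C@@H](OC(C)=O)C=C[C@@H](OC(C)=O)[C@H]1C(OC)OC | intermediate
8 | cyclohex-7-ene triol (C10 α-CH2OH/β-CH3; C9 β-OH; C6 β-OH; C5 β-CH(OMe)2) | OC[C@]1(C)[C@@H](O)C=C[C@@H](O)[C@H]1C(OC)OC | intermediate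
9 | bis-silyl ether (C10 α-CH2OTBS; C6 β-OTBS; free C9 β-OH; C5 β-CH(OMe)2; C7=C8) | CC(C)(C)[Si](C)(C)OC[C@]1(C)[C@@H](O)C=C[C@@H](O[Si](C)(C)C(C)(C)C)[C@H]1C(OC)OC | intermediate
10 | C9 β-acetate of 9 | CC(C)(C)[Si](C)(C)OC[C@]1(C)[C@@H](OC(C)=O)C=C[C@@H](O[Si](C)(C)C(C)(C)C)[C@H]1C(OC)OC | intermediate
11 | O-trimethylsilyl ketene acetal of 10 | CC(C)(C)[Si](C)(C)OC[C@]1(C)[C@@H](OC(=C)O[Si](C)(C)C)C=C[C@@H](O[Si](C)(C)C(C)(C)C)[C@H]1C(OC)OC | intermediate
12 | trimethylsilyl ester of 13 | CC(C)(C)[Si](C)(C)OC[C@]1(C)C=C[C@@H](CC(=O)O[Si](C)(C)C)[C@@H](O[Si](C)(C)C(C)(C)C)[C@H]1C(OC)OC | intermediate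
13 | C7 β-acetic acid (C7 β-CH2CO2H; C8=C9; C10 α-CH2OTBS; C6 β-OTBS; C5 β-CH(OMe)2) | CC(C)(C)[Si](C)(C)OC[C@]1(C)C=C[C@@H](CC(=O)O)[C@@H](O[Si](C)(C)C(C)(C)C)[C@H]1C(OC)OC | intermediate
14 | 8α,9α-dihydroxy acid derived from 13 | CC(C)(C)[Si](C)(C)OC[C@]1(C)[C@H](O)[C@H](O)[C@@H](CC(=O)O)[C@@H](O[Si](C)(C)C(C)(C)C)[C@H]1C(OC)OC | intermediate
15 | trans-fused 8,12-olide with free 9α-OH (C10 α-CH2OTBS; C6 β-OTBS; C5 β-CH(OMe)2) | CC(C)(C)[Si](C)(C)OC[C@]1(C)[C@H](O)[C@@H]2OC(=O)C[C@H]2[C@@H](O[Si](C)(C)C(C)(C)C)[C@H]1C(OC)OC | intermediate
16 | 13-(dimethylamino)-11βH-8,12-olide with free 9α-OH (Mannich base of 15) | CC(C)(C)[Si](C)(C)OC[C@]1(C)[C@H](O)[C@@H]2OC(=O)[C@H](CN(C)C)[C@H]2[C@@H](O[Si](C)(C)C(C)(C)C)[C@H]1C(OC)OC | intermediate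
17 | angelic acid ((Z)-2-methylbut-2-enoic acid) | C/C=C(/C)C(=O)O | starting material
18 | 9α-angelate of 16 | CC(C)(C)[Si](C)(C)OC[C@]1(C)[C@H](OC(=O)/C(C)=C\C)[C@@H]2OC(=O)[C@H](CN(C)C)[C@H]2[C@@H](O[Si](C)(C)C(C)(C)C)[C@H]1C(OC)OC | intermediate
19 | C10 α-hydroxymethyl compound (primary silyl ether of 18 removed) | OC[C@]1(C)[C@H](OC(=O)/C(C)=C\C)[C@@H]2OC(=O)[C@H](CN(C)C)[C@H]2[C@@H](O[Si](C)(C)C(C)(C)C)[C@H]1C(OC)OC | intermediate
20 | C10 α-formyl compound | O=C[C@]1(C)[C@H](OC(=O)/C(C)=C\C)[C@@H]2OC(=O)[C@H](CN(C)C)[C@H]2[C@@H](O[Si](C)(C)C(C)(C)C)[C@H]1C(OC)OC | intermediate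
21 | C10 α-vinyl compound (C5 β-CH(OMe)2 retained) | C=C[C@]1(C)[C@H](OC(=O)/C(C)=C\C)[C@@H]2OC(=O)[C@H](CN(C)C)[C@H]2[C@@H](O[Si](C)(C)C(C)(C)C)[C@H]1C(OC)OC | intermediate
22 | C5 β-formyl compound | C=C[C@]1(C)[C@H](OC(=O)/C(C)=C\C)[C@@H]2OC(=O)[C@H](CN(C)C)[C@H]2[C@@H](O[Si](C)(C)C(C)(C)C)[C@H]1C=O | intermediate
23 | C5 β-(2-methoxyvinyl) enol ether (E/Z mixture; alkene geometry left open) | C=C[C@]1(C)[C@H](OC(=O)/C(C)=C\C)[C@@H]2OC(=O)[C@H](CN(C)C)[C@H]2[C@@H](O[Si](C)(C)C(C)(C)C)[C@H]1C=COC | intermediate
24 | C5 β-(2-oxoethyl) aldehyde (C4H2–C15HO) | C=C[C@]1(C)[C@H](OC(=O)/C(C)=C\C)[C@@H]2OC(=O)[C@H](CN(C)C)[C@H]2[C@@H](O[Si](C)(C)C(C)(C)C)[C@H]1CC=O | intermediate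
25 | C4 (dimethylamino)methyl aldehyde (both C4 epimers; C4 left open) | C=C[C@]1(C)[C@H](OC(=O)/C(C)=C\C)[C@@H]2OC(=O)[C@H](CN(C)C)[C@H]2[C@@H](O[Si](C)(C)C(C)(C)C)[C@H]1C(CN(C)C)C=O | intermediate
26 | 6-O-TBS 13-(dimethylamino)-11,13-dihydro derivative of 29 (acrolein arm complete) | C=C[C@]1(C)[C@H](OC(=O)/C(C)=C\C)[C@@H]2OC(=O)[C@H](CN(C)C)[C@H]2[C@@H](O[Si](C)(C)C(C)(C)C)[C@H]1C(=C)C=O | intermediate
27 | trimethylammonium iodide of 26 | C=C[C@]1(C)[C@H](OC(=O)/C(C)=C\C)[C@@H]2OC(=O)[C@H](C[N+](C)(C)C)[C@H]2[C@@H](O[Si](C)(C)C(C)(C)C)[C@H]1C(=C)C=O.[I-] | intermediate
28 | 6-O-tert-butyldimethylsilyl ether of 29 | C=C[C@]1(C)[C@H](OC(=O)/C(C)=C\C)[C@@H]2OC(=O)C(=C)[C@H]2[C@@H](O[Si](C)(C)C(C)(C)C)[C@H]1C(=C)C=O | intermediate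
29 | CNP0320538.1 | C=C[C@]1(C)[C@H](OC(=O)/C(C)=C\C)[C@@H]2OC(=O)C(=C)[C@H]2[C@@H](O)[C@H]1C(=C)C=O | target

## Step count and least certain steps

Total step count: 18. Longest linear sequence: 18 steps (1 and 2 to 29); 5 and 17 enter as purchased compounds.

**Step 2 (key step).**
- What may go wrong: the cycloaddition may be slow, because a bis(acyloxy)diene is a weak nucleophile and the enal is β,β-disubstituted. Shielding of one enal face may be incomplete, so that the mirror-image series is carried along. The acidic catalyst may promote loss of acetic acid from the β-acetoxy aldehyde.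
- Fallback (sets out from 4 and 5, returns at 13): the cycloaddition is run with an achiral Lewis acid (Me2AlCl, CH2Cl2, −40 °C), which keeps the endo-formyl topology but gives racemic 6. The racemate is taken through steps 3 to 7, and racemic 13 is resolved by crystallisation of its salt with 1-phenylethylamine (the enantiomer that furnishes crystals with the drawn acid), the 1-phenylethylammonium carboxylate F1. Acidification of F1 with cold aqueous citric acid returns enantiopure 13.

**Step 5.**
- What may go wrong: the rate difference between the two secondary allylic hydroxyls may be too small, leading to silylation at C9 or to the tris-silyl ether.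
- Fallback (sets out from 8, returns at 9): the primary and the C9 hydroxyl of 8, a 1,3-diol, are bridged with tBu2Si(OTf)2 and 2,6-lutidine to give the di-tert-butylsilylene F2. The only free hydroxyl (C6) is silylated with TBSOTf and 2,6-lutidine to give the silylene silyl ether F3. HF·pyridine at 0 °C, the standard reagent for removing dialkoxydi-tert-butylsilanes, cleaves the silylene before the hindered secondary silyl ether and gives the C6-silylated diol F4. TBSCl (1.05 equiv) and imidazole then silylate the primary hydroxyl alone and give 9.

**Step 7.**
- What may go wrong: the acetate enolate may be C-silylated, and the [3,3] shift may be slow, because the C9–O bond has to turn pseudoaxial beside the quaternary centre and the new bond forms next to the C6 silyloxy group.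
- Fallback (sets out from 9, returns at 13): Johnson orthoester Claisen rearrangement of the free C9 alcohol 9 with MeC(OEt)3 and catalytic EtCO2H at 140 °C gives, by the same suprafacial shift, the ethyl ester F5. Saponification with LiOH in THF/H2O gives 13.

**Step 8.**
- What may go wrong: osmylation may occur on the β face or on both faces if the ring adopts the conformer with the C10 silyloxymethyl group pseudoaxial. The reaction of an alkene flanked by a quaternary and a tertiary carbon may also be sluggish.
- Fallback (sets out from 13, returns at 15): the primary silyl ether of 13 is removed with buffered HF·pyridine to give the hydroxy acid F6. Its α-oriented homoallylic hydroxyl directs stoichiometric OsO4 complexed with Me2NCH2CH2NMe2 (CH2Cl2, −78 °C) to the α face by hydrogen bonding. Cleavage of the osmate ester with aqueous NaHSO3 and lactonisation as in step 8 give the diol lactone F7. TBSCl (1.05 equiv) and imidazole restore the primary silyl ether and give 15.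

**Step 10.**
- What may go wrong: acylation of the axial, neopentylic C9 hydroxyl may be slow, and during it the activated angelate can isomerise to the tiglate and the Mannich base can lose dimethylamine on heating.
- Fallback (sets out from 16, returns at 18): 16 is acylated at room temperature with 2-[bis(2,2,2-trifluoroethoxy)phosphoryl]propanoic acid (DCC, DMAP) to give the phosphonate ester F8. A Still–Gennari olefination with acetaldehyde (KN(SiMe3)2, 18-crown-6, THF, −78 °C) then builds the Z-configured double bond of the angelate on the oxygen and gives 18.

## Further compounds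

F1 | step 2 | 1-phenylethylammonium carboxylate of 13 (cation drawn without its configuration) | CC(C)(C)[Si](C)(C)OC[C@]1(C)C=C[C@@H](CC(=O)[O-])[C@@H](O[Si](C)(C)C(C)(C)C)[C@H]1C(OC)OC.CC([NH3+])c1ccccc1
F2 | step 5 | di-tert-butylsilylene of 8 across the C10 CH2O and C9 oxygens (free C6 β-OH) | CC(C)(C)[Si]1(C(C)(C)C)OC[C@]2(C)[C@@H](O1)C=C[C@@H](O)[C@H]2C(OC)OC
F3 | step 5 | C6 β-O-TBS ether of F2 | CC(C)(C)[Si]1(C(C)(C)C)OC[C@]2(C)[C@@H](O1)C=C[C@@H](O[Si](C)(C)C(C)(C)C)[C@H]2C(OC)OC
F4 | step 5 | C6-silylated diol (C10 α-CH2OH; C9 β-OH; C6 β-OTBS; C5 β-CH(OMe)2) | OC[C@]1(C)[C@@H](O)C=C[C@@H](O[Si](C)(C)C(C)(C)C)[C@H]1C(OC)OC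
F5 | step 7 | ethyl ester of 13 | CC(C)(C)[Si](C)(C)OC[C@]1(C)C=C[C@@H](CC(=O)OCC)[C@@H](O[Si](C)(C)C(C)(C)C)[C@H]1C(OC)OC
F6 | step 8 | hydroxy acid (13 without the primary silyl group) | OC[C@]1(C)C=C[C@@H](CC(=O)O)[C@@H](O[Si](C)(C)C(C)(C)C)[C@H]1C(OC)OC
F7 | step 8 | diol lactone (15 without the primary silyl group) | OC[C@]1(C)[C@H](O)[C@@H]2OC(=O)C[C@H]2[C@@H](O[Si](C)(C)C(C)(C)C)[C@H]1C(OC)OC
F8 | step 10 | 9α-[2-(bis(2,2,2-trifluoroethoxy)phosphoryl)propanoate] of 16 (phosphonate carbon left open) | CC(C)(C)[Si](C)(C)OC[C@]1(C)[C@H](OC(=O)C(C)P(=O)(OCC(F)(F)F)OCC(F)(F)F)[C@@H]2OC(=O)[C@H](CN(C)C)[C@H]2[C@@H](O[Si](C)(C)C(C)(C)C)[C@H]1C(OC)OC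
A1 | alternative 1 | trans-fused bicyclic ethyl acetal with a C6 dithiane and the C5 methyl acrylate arm | C=C[C@]1(C)[C@H](O[Si](C)(C)C(C)(C)C)[C@@H]2O[C@H](OCC)C[C@H]2C3(SCCCS3)[C@H]1C(=C)C(=O)OC
A2 | alternative 2 | cyclised 8,12-olide with free C9 hydroxyl, C6 silyl ether and C15 p-methoxybenzyl ether | C=C[C@]1(C)[C@H](O)[C@@H]2OC(=O)C(=C)[C@H]2[C@@H](O[Si](C)(C)C(C)(C)C)[C@H]1C(=C)COCc1ccc(OC)cc1
A3 | alternative 3 | cyclohexanol with C7 methyl acrylate arm, C8 triethylsilyl ether, C9 angelate and C15 p-methoxybenzyl ether | C=C[C@]1(C)[C@H](OC(=O)/C(C)=C\C)[C@H](O[Si](CC)(CC)CC)[C@@H](C(=C)C(=O)OC)[C@@H](O)[C@H]1C(=C)COCc1ccc(OC)cc1
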